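The midnight run still held 58.1% of its starting material at 4.00 h. That leftover poses the decision on the dawn flask: leave it to 10 h in the hope of more target, or plan a different charge?

in all of them: starting material 0.15 M; gas 23 mM (held)

| charge | second substrate | remark | time |
|---|---|---|---|
| dawn | 0.075 M | the very flask that is asked about, followed so far |  |
| midnight | 0.037 M | run made earlier |  |
| flask | 0.0750 M |  | 10 h |

- dawn (time / min: target / %): 15.0: 8.3; 30.0: 15.1; 40.0: 19.7; 60.0: 26.3; 80.0: 30.9
- midnight (time / h: target / %): 0.833: 23.4; 1.50: 32.7; 2.50: 39.3; 3.00: 39.8; 4.00: 41.9

(readings scatter by 0.3 percentage points)

- at the start none of coupling partner is dissolved
- the numbers in the tables scatter with a standard deviation of 0.3 percentage points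
- steps under discussion: gas <-> coupling partner; second substrate + coupling partner <-> second product; starting material + coupling partner <-> target
- the reaction counts as stopped when no species that holds the starting material changes by six tenths of a point or more over the second half of the time

* which holds at 10 h: what has brought the reaction to rest, or that it has not come to rest (all of the starting material has reacted / forward and back rates have come level / it is still moving)
* how much target there is at 10 h, in percent of the starting material charged

Midnight's last reading gives 0.721 for target over starting material left; call this the end ratio. At rest it equals the equilibrium constant of the target step times the dissolved coupling partner, and here it is a reading with that reading's scatter. Gas is held at 23 mM in both runs. At 49.98 min the dawn run, with twice the second substrate, stands by the mean of its neighbouring readings at 23.0%, against midnight's 23.4%, so I carry the ratio across.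

For the speed, midnight had passed about half of its last reading by 0.833 h, and 10 h is 12.0 such spans. Read as half-lives, the spans up to midnight's last reading leave an estimated 1.5 percentage points still open there. My reckoning is therefore rest with forward and back rates level, at 41.9% target, perhaps that gap higher. Leave the dawn flask as charged, wait until 10 h, and expect about that figure.

The forecast says forward and back rates have come level and 43.5%, above my figure, holding that “the target/starting material ratio settles at a value independent of the second substrate”.

In the flask at 10 h, forward and back rates have come level, with 41.7% target.

    gas ⇌ coupling partner, rate k1*(csat - [coupling partner]) (kL = 0.00405 s⁻¹)
    second substrate + coupling partner ⇌ second product (K = 190 L mol⁻¹, k = 0.00226 L mol⁻¹ s⁻¹)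
    starting material + coupling partner ⇌ target (K = 31.3 L mol⁻¹, k = 0.00671 L mol⁻¹ s⁻¹)

By 1.00 h the target stood at 26.1% with coupling partner at 0.0205 M, and by 5.00 h at 41.3% with partner at 0.0226 M. Second substrate then went on from 46.8% to 27.7% of its charge while the target reached 41.7%. The end ratio comes to 0.715 against my 0.721. Stopping this flask at 2.10 h instead moves its target by 5 points. With 0.030 M of second substrate, the end ratio again gives 41.9%; that flask computes to 41.8% target and 58.2% starting material.

The runs are calculated for substances that don't exist.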